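**Plan**

- Atom labels follow the target throughout: ring C1 (C=O), C2=C3, C4 (CHOH), C5 (CH2), C6 (quaternary C–OH); side chain C1', C2' (CHOH) to C17'.
- Cuts: first the C6–O bond, then C4–H (ketone reduction), then the C1'–C6 bond (aryl Grignard plus terminal epoxide) and the C1'–C2' bond (sulfur ylide plus aldehyde). The enabling feature is that the C2' and C6 oxygens are 1,3-related and C6 is β to C4, so with C4 as the carbonyl and C5=C6 as an alkene of a quinone monoketal ring, the C2' oxygen can pass an oxygen to C6 through a six-membered dioxaborinane.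
- Forward: palmitoleic acid is extended to the C17 (S)-epoxide and joined to a 2,5-dimethoxyphenyl ring. The arene becomes the carbocycle (bisketal, then 4-keto monoketal), the dioxaborinane closes at C6, C4 is reduced, and boronate and ketal are removed.
- Stereochemistry: C2' from hydrolytic kinetic resolution; C6 relayed from C2' through the chair dioxaborinane; C4 from a catalyst-controlled CBS reduction; the Z-alkene comes from palmitoleic acid.

Key step: step 8

**Route**

Step 1
Reactants: 1 palmitoleic acid, (9Z)-hexadec-9-enoic acid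
Product: 2 (9Z)-hexadec-9-en-1-ol
Conditions: LiAlH4, THF, 0 °C → rt; aqueous work-up
Reagents that add atoms: none
Why: LiAlH4 reduction of a carboxylic acid to the primary alcohol is standard and leaves the isolated Z-alkene untouched.

Step 2
Reactants: 2 (9Z)-hexadec-9-en-1-ol
Product: 3 (9Z)-hexadec-9-enal
Conditions: TEMPO (10 mol%), PhI(OAc)2, CH2Cl2, rt
Reagents that add atoms: none
Why: TEMPO-catalysed alcohol oxidation with PhI(OAc)2 as terminal oxidant should stop at the aldehyde and neither epoxidise nor isomerise the Z-alkene.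

Step 3
Reactants: 3 (9Z)-hexadec-9-enal
Product: 4 rac-2-[(8Z)-pentadec-8-en-1-yl]oxirane
Conditions: Me3S+ I−, NaH, DMSO–THF, 0 °C → rt
Reagents that add atoms: trimethylsulfonium iodide, C[S+](C)C.[I-]
Why: In this Corey–Chaykovsky epoxidation the sulfonium methylide adds to the aldehyde and the betaine closes to the terminal epoxide, supplying C1'; an ylide is chosen because a peracid route through the terminal alkene would attack the internal Z-alkene first.

Step 4
Reactants: 4 rac-2-[(8Z)-pentadec-8-en-1-yl]oxirane
Product: 5 (2S)-2-[(8Z)-pentadec-8-en-1-yl]oxirane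
Conditions: (S,S)-(salen)Co(OAc) (0.5 mol%; salen = N,N'-bis(3,5-di-tert-butylsalicylidene)cyclohexane-1,2-diamine dianion, trivalent cobalt), H2O (0.55 equiv), THF, 0 °C → rt
Reagents that add atoms: none
Why: In the Jacobsen hydrolytic kinetic resolution the (S,S)-catalyst should hydrolyse the (R)-epoxide selectively, as is general for alkyl oxiranes, so the unreacted (S)-epoxide (at most half of the material) fixes C2' and is separated from the polar diol.

Step 5
Reactants: 5 (2S)-2-[(8Z)-pentadec-8-en-1-yl]oxirane; 6 2-bromo-1,4-dimethoxybenzene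
Product: 8 (2S,10Z)-1-(2,5-dimethoxyphenyl)heptadec-10-en-2-ol, via arylmagnesium bromide 7 (not isolated)
Conditions: 6, Mg, THF, 40 °C; then CuI (10 mol%), 5, THF, −30 → 0 °C; then H2O
Reagents that add atoms: none
Why: Copper-catalysed SN2 opening of a terminal epoxide by an aryl Grignard reagent occurs at the unsubstituted carbon, forming the C1'–aryl bond without touching the C2' stereocentre.

Step 6
Reactants: 8 (2S,10Z)-1-(2,5-dimethoxyphenyl)heptadec-10-en-2-ol
Product: 9 (2S,10Z)-1-(3,3,6,6-tetramethoxycyclohexa-1,4-dien-1-yl)heptadec-10-en-2-ol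
Conditions: Pt anode, Pt cathode, undivided cell, 1% KOH in MeOH, 0 °C, constant current (about 2.5 F/mol)
Reagents that add atoms: methanol, CO
Why: Anodic methoxylation of a 1,4-dimethoxyarene in basic methanol is the standard route to quinone bisketals, and the arene is oxidised at a much lower potential than the isolated alkene or the secondary alcohol.

Step 7
Reactants: 9 (2S,10Z)-1-(3,3,6,6-tetramethoxycyclohexa-1,4-dien-1-yl)heptadec-10-en-2-ol
Product: 10 3-[(2S,10Z)-2-hydroxyheptadec-10-en-1-yl]-4,4-dimethoxycyclohexa-2,5-dien-1-one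
Conditions: 5% aq. AcOH, acetone, 0 °C → rt
Reagents that add atoms: water, O
Why: In this regioselective monohydrolysis of a quinone bisketal the ketal remote from the side chain should ionise faster, because its allylic oxocarbenium ion places positive charge on the alkyl-bearing carbon and it is less hindered, so the carbonyl appears at C4 and the C1 ketal stays.

Step 8
Reactants: 10 3-[(2S,10Z)-2-hydroxyheptadec-10-en-1-yl]-4,4-dimethoxycyclohexa-2,5-dien-1-one; 11 phenylboronic acid
Product: 13 (4S,6R)-11,11-dimethoxy-4-[(8Z)-pentadec-8-en-1-yl]-2-phenyl-1,3-dioxa-2-boraspiro[5.5]undec-9-en-8-one, via boronic hemiester 12 (not isolated)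
Conditions: PhB(OH)2 (1.3 equiv), quinuclidine (20 mol%), 4 Å MS, toluene, 45 °C
Reagents that add atoms: none
Why: Proposed new method: 11 condenses with the C2' hydroxyl to hemiester 12, whose B–OH oxygen becomes nucleophilic when the amine coordinates boron and adds to C6, the side-chain-bearing β-carbon of the C4 enone, after which the dienolate is protonated at C5; the closest known reaction type is the amine-promoted intramolecular oxa-Michael addition of boronic acid hemiesters of δ-hydroxy enones, which has not been shown at a β,β-disubstituted carbon of a quinone monoketal. The dioxaborinane (O–B–O–C6–C1'–C2') closes in the 6-exo-trig mode. The new C6 stereocentre is controlled by C2' through the chair dioxaborinane, in which the C2' chain and the bulky C1 ketal carbon are equatorial and C5 is axial, and because the addition is reversible this more stable spiro chair should accumulate and give (6R). The step needs site selectivity for C6 over the unsubstituted β-carbon C2, which the tether secures because it can reach only C6 and the sieves remove any free external oxygen nucleophile. The cross-conjugated quinone monoketal is a strong acceptor, which is why addition to the hindered carbon should still be feasible.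

Step 9
Reactants: 13 (4S,6R)-11,11-dimethoxy-4-[(8Z)-pentadec-8-en-1-yl]-2-phenyl-1,3-dioxa-2-boraspiro[5.5]undec-9-en-8-one
Product: 14 (4S,6S,8S)-11,11-dimethoxy-4-[(8Z)-pentadec-8-en-1-yl]-2-phenyl-1,3-dioxa-2-boraspiro[5.5]undec-9-en-8-ol (C6 is unchanged in space; only its descriptor changes)
Conditions: (R)-2-methyl-CBS-oxazaborolidine (30 mol%), catecholborane (2 equiv), toluene, −78 °C; aqueous work-up
Reagents that add atoms: none
Why: In this Corey–Bakshi–Shibata reduction the (R)-oxazaborolidine should bind the C4 carbonyl on the side of the C5 methylene (small flank), away from the C3 alkene (large flank), and deliver hydride under reagent control to give the (4S)-allylic alcohol with the hydroxyl cis to the C6 oxygen, while catecholborane at this temperature reduces the enone 1,2 and does not hydroborate the chain alkene.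

Step 10
Reactants: 14 (4S,6S,8S)-11,11-dimethoxy-4-[(8Z)-pentadec-8-en-1-yl]-2-phenyl-1,3-dioxa-2-boraspiro[5.5]undec-9-en-8-ol
Product: 15 (1R,3S)-1-[(2S,10Z)-2-hydroxyheptadec-10-en-1-yl]-6,6-dimethoxycyclohex-4-ene-1,3-diol
Conditions: 30% aq. H2O2, NaHCO3, THF–H2O, 0 °C → rt
Reagents that add atoms: none
Why: In this oxidative cleavage of an arylboronic ester, hydroperoxide adds to boron, phenyl migrates to oxygen and the borate hydrolyses to the free 1,3-diol, and with the ketone already reduced there is no enone for the peroxide to epoxidise.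

Step 11
Reactants: 15 (1R,3S)-1-[(2S,10Z)-2-hydroxyheptadec-10-en-1-yl]-6,6-dimethoxycyclohex-4-ene-1,3-diol
Product: 16 (4S,6R)-4,6-dihydroxy-6-[(2S,10Z)-2-hydroxyheptadec-10-en-1-yl]cyclohex-2-en-1-one
Conditions: 0.5 M aq. HCl, THF, 0 °C → rt
Reagents that add atoms: water, O
Why: Acid-catalysed ketal hydrolysis through the allylic oxocarbenium ion unveils the C1 ketone and thus the enone, and dilute acid at low temperature is chosen because the γ-hydroxy enone can dehydrate.

**Compound list**

1 | palmitoleic acid, (9Z)-hexadec-9-enoic acid | CCCCCC/C=C\CCCCCCCC(=O)O | starting material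
2 | (9Z)-hexadec-9-en-1-ol | CCCCCC/C=C\CCCCCCCCO | intermediate
3 | (9Z)-hexadec-9-enal | CCCCCC/C=C\CCCCCCCC=O | intermediate
4 | rac-2-[(8Z)-pentadec-8-en-1-yl]oxirane | CCCCCC/C=C\CCCCCCCC1CO1 | intermediate
5 | (2S)-2-[(8Z)-pentadec-8-en-1-yl]oxirane | CCCCCC/C=C\CCCCCCC[C@H]1CO1 | intermediate
6 | 2-bromo-1,4-dimethoxybenzene | COc1ccc(OC)c(Br)c1 | starting material
7 | (2,5-dimethoxyphenyl)magnesium bromide (formed in the flask) | COc1ccc(OC)c([Mg]Br)c1 | intermediate
8 | (2S,10Z)-1-(2,5-dimethoxyphenyl)heptadec-10-en-2-ol | CCCCCC/C=C\CCCCCCC[C@H](O)Cc1cc(OC)ccc1OC | intermediate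
9 | (2S,10Z)-1-(3,3,6,6-tetramethoxycyclohexa-1,4-dien-1-yl)heptadec-10-en-2-ol | CCCCCC/C=C\CCCCCCC[C@H](O)CC1=CC(OC)(OC)C=CC1(OC)OC | intermediate
10 | 3-[(2S,10Z)-2-hydroxyheptadec-10-en-1-yl]-4,4-dimethoxycyclohexa-2,5-dien-1-one | CCCCCC/C=C\CCCCCCC[C@H](O)CC1=CC(=O)C=CC1(OC)OC | intermediate
11 | phenylboronic acid | OB(O)c1ccccc1 | starting material
12 | phenylboronic acid hemiester of 10 at the C2' oxygen (formed in the flask) | CCCCCC/C=C\CCCCCCC[C@H](OB(O)c1ccccc1)CC2=CC(=O)C=CC2(OC)OC | intermediate
13 | (4S,6R)-11,11-dimethoxy-4-[(8Z)-pentadec-8-en-1-yl]-2-phenyl-1,3-dioxa-2-boraspiro[5.5]undec-9-en-8-one | CCCCCC/C=C\CCCCCCC[C@H]2C[C@@]1(OB(c3ccccc3)O2)CC(=O)C=CC1(OC)OC | intermediate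
14 | (4S,6S,8S)-11,11-dimethoxy-4-[(8Z)-pentadec-8-en-1-yl]-2-phenyl-1,3-dioxa-2-boraspiro[5.5]undec-9-en-8-ol | CCCCCC/C=C\CCCCCCC[C@H]2C[C@@]1(OB(c3ccccc3)O2)C[C@H](O)C=CC1(OC)OC | intermediate
15 | (1R,3S)-1-[(2S,10Z)-2-hydroxyheptadec-10-en-1-yl]-6,6-dimethoxycyclohex-4-ene-1,3-diol | CCCCCC/C=C\CCCCCCC[C@H](O)C[C@@]1(O)C[C@H](O)C=CC1(OC)OC | intermediate
16 | (4S,6R)-4,6-dihydroxy-6-[(2S,10Z)-2-hydroxyheptadec-10-en-1-yl]cyclohex-2-en-1-one | CCCCCC/C=C\CCCCCCC[C@H](O)C[C@@]1(O)C[C@H](O)C=CC1=O | target

**Count and risks**

Total step count: 11. Longest linear sequence: 11 steps (1 to 16); the aryl partner 6 and the boronic acid 11 are used as bought.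

Steps most likely to fail:

Step 8 (the proposed new method). The tethered oxygen may fail to add to the hindered, fully substituted β-carbon, or the addition may revert faster than the spiro boronate accumulates. The fallback gives up the conjugate addition and installs the C6 oxygen by known epoxide chemistry. It sets out from bisketal 9. Hydroxyl-directed epoxidation of the trisubstituted ring alkene, which is homoallylic to the C2' hydroxyl (VO(acac)2, tBuOOH, CH2Cl2), would give epoxy bisketal F1; only modest 1,3-induction is expected, so the diastereomer with oxygen on the required face would be separated. LiBEt3H in THF should open the epoxide at the secondary carbon C5, since the quaternary C6 cannot undergo SN2, giving tertiary alcohol F2. Dilute aqueous acetic acid should then hydrolyse the C4 ketal, the only one without a hydroxyl on the neighbouring carbon, to β-hydroxy enone F3. Condensation of F3 with 11 (MgSO4, CH2Cl2, no base) closes the same dioxaborinane, and the route is rejoined at 13, which is reduced at once.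

Step 9. Facial selectivity may be poor, because the methylene flank of the C4 carbonyl carries the quaternary spiro carbon and the size difference read by the catalyst is small, and the ring may impose an opposing bias. The fallback uses substrate control followed by inversion and sets out from 13. Luche reduction (NaBH4, CeCl3·7H2O, MeOH, −78 °C) gives the allylic alcohol; if the 4S epimer dominates it is simply 14. If axial hydride delivery gives mainly the C8 epimer of 14, F4, this single free hydroxyl is inverted by a Mitsunobu reaction (4-nitrobenzoic acid, PPh3, DIAD, THF) to the 4-nitrobenzoate of 14, F5. K2CO3 in MeOH cleaves the ester, and the crude material, in which the boronate may be partly methanolysed, is taken straight into the conditions of step 10, so the route is rejoined at 15.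

Step 7. Regiocontrol may be lost in the monohydrolysis, through cleavage of the ketal next to the side chain, cleavage of both ketals, or capture of an oxocarbenium ion by the side-chain hydroxyl. The fallback fixes the position of the carbonyl with a phenol oxygen and sets out from epoxide 5. Commercial 3-bromo-4-methoxyphenol is silylated (TBSCl, imidazole, DMF) to (3-bromo-4-methoxyphenoxy)(tert-butyl)dimethylsilane F6 and converted with Mg into its Grignard reagent F7. Copper-catalysed opening of 5 (CuI, THF) gives silyl ether alcohol F8, and Bu4NF in THF frees the phenol F9. Oxidative dearomatisation with PhI(OAc)2 in MeOH at 0 °C converts the 4-methoxyphenol directly into the 4,4-dimethoxy dienone, so the route is rejoined at 10 without a bisketal.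

**Further compounds**

F1 | step 8 | (1R,6S)-1-[(2S,10Z)-2-hydroxyheptadec-10-en-1-yl]-2,2,5,5-tetramethoxy-7-oxabicyclo[4.1.0]hept-3-ene | CCCCCC/C=C\CCCCCCC[C@H](O)C[C@@]12O[C@@H]1C(OC)(OC)C=CC2(OC)OC
F2 | step 8 | (1R)-1-[(2S,10Z)-2-hydroxyheptadec-10-en-1-yl]-2,2,5,5-tetramethoxycyclohex-3-en-1-ol | CCCCCC/C=C\CCCCCCC[C@H](O)C[C@@]1(O)CC(OC)(OC)C=CC1(OC)OC
F3 | step 8 | (5R)-5-hydroxy-5-[(2S,10Z)-2-hydroxyheptadec-10-en-1-yl]-4,4-dimethoxycyclohex-2-en-1-one | CCCCCC/C=C\CCCCCCC[C@H](O)C[C@@]1(O)CC(=O)C=CC1(OC)OC
F4 | step 9 | C8 epimer of 14 (hydroxyl trans to the C6 oxygen) | CCCCCC/C=C\CCCCCCC[C@H]2C[C@@]1(OB(c3ccccc3)O2)C[C@@H](O)C=CC1(OC)OC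
F5 | step 9 | 4-nitrobenzoate of 14 (ester oxygen cis to the C6 oxygen) | CCCCCC/C=C\CCCCCCC[C@H]2C[C@@]1(OB(c3ccccc3)O2)C[C@H](OC(=O)c4ccc(cc4)[N+](=O)[O-])C=CC1(OC)OC
F6 | step 7 | (3-bromo-4-methoxyphenoxy)(tert-butyl)dimethylsilane | COc1ccc(O[Si](C)(C)C(C)(C)C)cc1Br
F7 | step 7 | [5-(tert-butyldimethylsilyloxy)-2-methoxyphenyl]magnesium bromide | COc1ccc(O[Si](C)(C)C(C)(C)C)cc1[Mg]Br
F8 | step 7 | (2S,10Z)-1-[5-(tert-butyldimethylsilyloxy)-2-methoxyphenyl]heptadec-10-en-2-ol | CCCCCC/C=C\CCCCCCC[C@H](O)Cc1cc(O[Si](C)(C)C(C)(C)C)ccc1OC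
F9 | step 7 | 3-[(2S,10Z)-2-hydroxyheptadec-10-en-1-yl]-4-methoxyphenol | CCCCCC/C=C\CCCCCCC[C@H](O)Cc1cc(O)ccc1OC
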